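In a one-step world Z would fall with a single time constant, so we first ask which one-step world this flask resembles. The winter run is this same flask, followed for its first 60.0 min:

| setting | winter | flask |
|---|---|---|
| Z | 1.5 M | 1.5 M |
| remark | the very flask that is asked about, followed so far |  |
| time |  | 2.5 h |

winter run (percent of the Z charged)

| time / min | Z / % | X / % |
|---|---|---|
| 10.0 | 83 | 0 |
| 20.0 | 69 | 6 |
| 30.0 | 61 | 1 |
| 40.0 | 49 | 3 |
| 50.0 | 49 | 6 |
| 60.0 | 44 | 3 |

(each reading ± 2 percentage points)

- in percentages every species weighs as the Z in it: one G or L counts as two
- reactions considered so far: Z + 2 X -> 3 X; Z -> X; Z + X -> G; 2 Z -> L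

1. amount of Z in percent of the Z charged, at 8.0 min, 40 min and 2.5 h

Z reads 44 % at the end of the winter run, while X reads between 0 % and 6 %, so most of the lost Z has gone to something not read. Two extreme flasks fit that, and both can be solved in the head.

In the first, Z turns slowly into X and each X at once takes another Z into G. If we treat that fast step as settled, X stays small and the loss goes as [Z]. Z then decays exponentially, and the last reading gives a time constant of 73.1 min, which leaves 12.8 % at 2.5 h.

In the second, two Z join to L, the loss goes as [Z] squared, and the decay slows as Z thins out. Its one constant is the pairing time 47.1 min, the time in which this step alone halves the charge, known in the field as the second-order half-life. The share of Z left is one over one plus time divided by pairing time, which gives 85.5 % at 8.0 min, 54.1 % at 40 min and 23.9 % at 2.5 h.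

Both worlds pass through the last reading, and after it the exponential falls further, so a flask with both routes ends between them. The readings lean towards pairing: the pairing time is 48.8 min from the first reading and 46.9 min from the third, whereas the exponential constant drifts from 53.7 min to 73.1 min. We keep the pairing values for the two early times. For 2.5 h we judge the flask to lie at 21.1 %, a quarter of the way down the bracket.

The forecast, reading that “the loss looks second order in Z”, gives 85 %, 54 % and 24 %, which puts it higher than our figure at 2.5 h.

The flask gives 85.4 %, 53.0 % and 20.5 %, which at 2.5 h is nearer the pairing end of the bracket.

    Z + 2 X → 3 X (k = 5.80 × 10⁻⁴ /M²/s)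
    Z → X (k = 2.30 × 10⁻⁵ /s)
    Z + X → G (k = 9.70 × 10⁻⁵ /M/s)
    2 Z → L (k = 1.10 × 10⁻⁴ /M/s)

Take the pairing step out of the same run and 65.1 % of Z remains at 2.5 h instead of 20.5 %, so pairing is the main reason for the loss, covering 56 % of what is missing. In this flask it uses Z 14 times as fast as the step Z -> X at the start, and still 2.9 times as fast at 2.5 h. The pairing time of 47.1 min was read from the total loss of Z in the winter run, the other routes included, and the 23.9 % it gave stands 3.4 percentage points above the flask at 2.5 h.

All runs were generated by integration for substances that don't exist.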